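**Retrosynthetic overview**
1. 15 ⇒ 14: the biaryl bond, which closes the bridged eight-membered ring, is made last by oxidative ortho–ortho coupling of a cis-2-aryl-4-benzyl oxolane.
2. 14 ⇒ 9 + 10: the C7–aryl bond comes from reductive coupling of an oxolane-3-carbaldehyde (as its tosylhydrazone) with an arylboronic acid.
3. 9 ⇒ 6: the oxolane ring (C8–C9 bond) comes from a formaldehyde oxocarbenium / enol carbamate cyclisation that also releases C7 as an aldehyde.
4. 6 ⇒ 2 + 3: the key C7′–C8′ bond comes from an asymmetric homoaldol addition of a titanated crotyl carbamate (a chiral homoenolate equivalent) to 3,4,5-trimethoxybenzaldehyde.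
5. Ring order: oxolane first (step 3), eight-membered ring last (step 5).

Assumption: the SMILES defines only the three sp3 centres, which are 7′S, 8S, 8′S (C7′ = ArCH–O, C8′ = CHMe, C8 = CH bearing C7H2Ar and C9H2O); the biaryl axis is taken as the one the oxygen bridge enforces. On the oxolane the aryl and benzyl groups are cis to each other and both trans to methyl.

**Step 1**
Reactants: 1 (E)-but-2-en-1-ol
Product: 2 (E)-but-2-en-1-yl N,N-diisopropylcarbamate
Conditions: NaH, THF, 0 °C; then iPr2NCOCl, reflux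
Reagents that add atoms: N,N-diisopropylcarbamoyl chloride, CC(C)N(C(C)C)C(Cl)=O
Why: O-carbamoylation of the sodium alkoxide (carbamate formation) installs the dipole-stabilising group needed for α-lithiation, with no stereocentre formed and the (E)-alkene untouched.

**Step 2**
Reactants: 2 (E)-but-2-en-1-yl N,N-diisopropylcarbamate; 3 3,4,5-trimethoxybenzaldehyde
Product: 6 (1Z,3S,4S)-4-hydroxy-3-methyl-4-(3,4,5-trimethoxyphenyl)but-1-en-1-yl N,N-diisopropylcarbamate, via lithiated carbamate sparteine complex 4 (not isolated), via allyltitanium triisopropoxide 5 (not isolated)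
Conditions: n-BuLi, (−)-sparteine, pentane/cyclohexane, −70 °C (crystallisation of 4); Ti(OiPr)4, −70 °C; 3 in toluene, −70 °C; 2 M HCl
Reagents that add atoms: none
Why: Hoppe asymmetric homoaldol reaction, in which sparteine-mediated α-lithiation with crystallisation-driven dynamic resolution gives the (S)-lithium complex, titanation with inversion gives the (R)-allyltitanium homoenolate equivalent, and γ-attack on the aldehyde through a closed Zimmerman–Traxler chair (carbamoyloxy axial, methyl and aryl equatorial) gives the (Z)-anti adduct, setting C7′ and C8′ as (S,S) while making the β-carbon of a masked butanal the nucleophile toward the aldehyde carbon.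

**Step 3**
Reactants: 6 (1Z,3S,4S)-4-hydroxy-3-methyl-4-(3,4,5-trimethoxyphenyl)but-1-en-1-yl N,N-diisopropylcarbamate
Product: 9 (3S,4S,5S)-4-methyl-5-(3,4,5-trimethoxyphenyl)oxolane-3-carbaldehyde, via MOM ether 7 (not isolated), via methoxy carbamate acetal 8 (not isolated)
Conditions: CH2(OMe)2, BF3·OEt2, CH2Cl2, −78 → 0 °C; then 1 M HCl/THF, 0 °C
Reagents that add atoms: dimethoxymethane, COCOC; water, O
Why: Proposed new method: transacetalisation gives MOM ether 7, BF3 ionises it to the O-methylene oxocarbenium ion, and the nucleophilic β-carbon of the (Z)-enol carbamate closes the five-membered ring (Mukaiyama/Prins-type cyclisation, closest known reaction being the BF3-mediated condensation of 4-hydroxy-1-alkenyl carbamates with aldehydes or their acetals to oxolane-3-carbaldehydes), attack occurring on the alkene face anti to the C8′ methyl in the A(1,3)-minimised conformer so that C8 is set trans to methyl and cis to aryl (also the thermodynamic arrangement of this epimerisable centre), after which aqueous acid hydrolyses the methoxy(carbamoyloxy)methyl group of 8 to the aldehyde.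

**Step 4**
Reactants: 9 (3S,4S,5S)-4-methyl-5-(3,4,5-trimethoxyphenyl)oxolane-3-carbaldehyde; 10 (3,4,5-trimethoxyphenyl)boronic acid
Product: 14 (2S,3S,4S)-3-methyl-2-(3,4,5-trimethoxyphenyl)-4-[(3,4,5-trimethoxyphenyl)methyl]oxolane, via tosylhydrazone 11 (not isolated), via diazoalkane 12 (not isolated), via benzylic boronic acid 13 (not isolated)
Conditions: TsNHNH2, 1,4-dioxane, 80 °C; then 10, K2CO3, 110 °C
Reagents that add atoms: none
Why: Barluenga-type metal-free reductive coupling, in which the tosylhydrazone gives a diazoalkane (Bamford–Stevens), this adds to the arylboronic acid with 1,2-aryl shift and loss of N2, and protodeboronation leaves the C7 methylene, the ring stereocentres being untouched and any epimerisation at C8 through the hydrazone returning the same all-trans isomer.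

**Step 5**
Reactants: 14 (2S,3S,4S)-3-methyl-2-(3,4,5-trimethoxyphenyl)-4-[(3,4,5-trimethoxyphenyl)methyl]oxolane
Product: 15 (7′S,8S,8′S)-3,4,5,3′,4′,5′-hexamethoxy-7′,9-epoxy-2,2′-cyclolignan (target)
Conditions: PhI(OCOCF3)2, BF3·OEt2, CH2Cl2 (0.01 M), −40 °C
Reagents that add atoms: none
Why: non-phenolic oxidative biaryl coupling with a trivalent iodine oxidant (Kita-type, arene radical cation), in which the para positions are blocked by methoxy groups and the two free ortho positions of each ring are equivalent, so the cis-held aryl and benzyl groups close the eight-membered ring ortho–ortho without touching any sp3 centre, and the biaryl axis takes the twist the oxygen bridge allows.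

**Compound list**
1 | (E)-but-2-en-1-ol | C/C=C/CO | starting material
2 | (E)-but-2-en-1-yl N,N-diisopropylcarbamate | C/C=C/COC(=O)N(C(C)C)C(C)C | intermediate
3 | 3,4,5-trimethoxybenzaldehyde | COc1cc(C=O)cc(OC)c1OC | starting material
4 | (S)-(E)-1-lithiobut-2-enyl N,N-diisopropylcarbamate, as its (−)-sparteine complex (SMILES of the organolithium part) | C/C=C/[C@H]([Li])OC(=O)N(C(C)C)C(C)C | intermediate
5 | (R)-(E)-1-(triisopropoxytitanio)but-2-enyl N,N-diisopropylcarbamate | C/C=C/[C@@H]([Ti](OC(C)C)(OC(C)C)OC(C)C)OC(=O)N(C(C)C)C(C)C | intermediate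
6 | (1Z,3S,4S)-4-hydroxy-3-methyl-4-(3,4,5-trimethoxyphenyl)but-1-en-1-yl N,N-diisopropylcarbamate (anti) | COc1cc(cc(OC)c1OC)[C@@H](O)[C@@H](C)/C=C\OC(=O)N(C(C)C)C(C)C | intermediate
7 | (1Z,3S,4S)-4-(methoxymethoxy)-3-methyl-4-(3,4,5-trimethoxyphenyl)but-1-en-1-yl N,N-diisopropylcarbamate | COc1cc(cc(OC)c1OC)[C@@H](OCOC)[C@@H](C)/C=C\OC(=O)N(C(C)C)C(C)C | intermediate
8 | methoxy[(3S,4S,5S)-4-methyl-5-(3,4,5-trimethoxyphenyl)oxolan-3-yl]methyl N,N-diisopropylcarbamate (both epimers at the acetal carbon) | COc1cc(cc(OC)c1OC)[C@H]1OC[C@@H](C(OC)OC(=O)N(C(C)C)C(C)C)[C@@H]1C | intermediate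
9 | (3S,4S,5S)-4-methyl-5-(3,4,5-trimethoxyphenyl)oxolane-3-carbaldehyde (all-trans) | COc1cc(cc(OC)c1OC)[C@H]1OC[C@@H](C=O)[C@@H]1C | intermediate
10 | (3,4,5-trimethoxyphenyl)boronic acid | COc1cc(cc(OC)c1OC)B(O)O | starting material
11 | (E)-N-tosylhydrazone of aldehyde 9 (ring configuration as in 9) | COc1cc(cc(OC)c1OC)[C@H]1OC[C@@H](/C=N/NS(=O)(=O)c2ccc(C)cc2)[C@@H]1C | intermediate
12 | diazomethyl compound from 11 (ring configuration as in 9) | COc1cc(cc(OC)c1OC)[C@H]1OC[C@@H](C=[N+]=[N-])[C@@H]1C | intermediate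
13 | [(3S,4S,5S)-4-methyl-5-(3,4,5-trimethoxyphenyl)oxolan-3-yl](3,4,5-trimethoxyphenyl)methylboronic acid (both epimers at the boron-bearing carbon) | COc1cc(cc(OC)c1OC)[C@H]1OC[C@@H](C(B(O)O)c2cc(OC)c(OC)c(OC)c2)[C@@H]1C | intermediate
14 | (2S,3S,4S)-3-methyl-2-(3,4,5-trimethoxyphenyl)-4-[(3,4,5-trimethoxyphenyl)methyl]oxolane | COc1cc(cc(OC)c1OC)[C@H]1OC[C@@H](Cc2cc(OC)c(OC)c(OC)c2)[C@@H]1C | intermediate
15 | (7′S,8S,8′S)-3,4,5,3′,4′,5′-hexamethoxy-7′,9-epoxy-2,2′-cyclolignan (CNP0392777.1) | COc1cc2c(c(OC)c1OC)-c1c(cc(OC)c(OC)c1OC)[C@H]1OC[C@@H](C2)[C@@H]1C | target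

**Totals**
Total step count: 5. Longest linear sequence: 5 (1 → 2 → 6 → 9 → 14 → 15).

The enantiomeric purity from step 2 is typically not complete; it can be raised by recrystallising 6 or 14.

**Three steps most likely to fail**

Step 3 (formaldehyde oxocarbenium / enol carbamate cyclisation). The step is unprecedented with a formaldehyde acetal. The electron-rich ring could also capture the carbamoyloxy-stabilised cation (Friedel–Crafts), or the benzylic alcohol could ionise. The fallback sets out from 6 and comes back to the route at 14, so it also bypasses step 4. Compound 6 is cyclised with catalytic MeSO3H in MeOH to the lactol ether (4S,5S)-2-methoxy-4-methyl-5-(3,4,5-trimethoxyphenyl)oxolane F1. This is oxidised with mCPBA/BF3·OEt2 to the trans lactone (4S,5S)-4-methyl-5-(3,4,5-trimethoxyphenyl)oxolan-2-one F2. Its lithium enolate (LiN(SiMe3)2, THF, −78 °C) is alkylated with commercial 3,4,5-trimethoxybenzyl bromide anti to the neighbouring methyl, giving (3S,4S,5S)-4-methyl-3-[(3,4,5-trimethoxyphenyl)methyl]-5-(3,4,5-trimethoxyphenyl)oxolan-2-one F3. Reduction with i-Bu2AlH at −78 °C gives the lactol (3S,4S,5S)-4-methyl-3-[(3,4,5-trimethoxyphenyl)methyl]-5-(3,4,5-trimethoxyphenyl)oxolan-2-ol F4, and Et3SiH/BF3·OEt2 at −78 °C removes the anomeric hydroxyl to give 14.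

Step 5 (oxidative closure of the bridged biaryl). The bicyclic product is strained, and the benzylic ether may be oxidised or the substrate may oligomerise. The fallback sets out from 14 and comes back at 15. Both rings are brominated at their free ortho positions with N-bromosuccinimide in MeCN to give (2S,3S,4S)-2-(2-bromo-3,4,5-trimethoxyphenyl)-4-[(2-bromo-3,4,5-trimethoxyphenyl)methyl]-3-methyloxolane F6. This is closed by intramolecular reductive biaryl coupling with stoichiometric zerovalent nickel (Ni(cod)2, 2,2′-bipyridine, DMF, 60 °C, high dilution) to give 15.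

Step 4 (reductive coupling through the tosylhydrazone). The diazoalkane may undergo 1,2-hydride shift to an alkene, or the β-alkoxy hydrazone may ring-open under base. The fallback sets out from 9 and comes back at 14. Commercial 3,4,5-(MeO)3C6H2MgBr in THF at −78 °C adds to the aldehyde to give the carbinol [(3S,4S,5S)-4-methyl-5-(3,4,5-trimethoxyphenyl)oxolan-3-yl](3,4,5-trimethoxyphenyl)methanol F5 as a mixture of carbinol epimers. Ionic hydrogenation (Et3SiH, CF3CO2H, CH2Cl2, −20 °C) removes the doubly activated benzylic hydroxyl to give 14.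

**Further compounds**
F1 | step 3 | (4S,5S)-2-methoxy-4-methyl-5-(3,4,5-trimethoxyphenyl)oxolane (anomer mixture) | COc1cc(cc(OC)c1OC)[C@H]1OC(OC)C[C@@H]1C
F2 | step 3 | (4S,5S)-4-methyl-5-(3,4,5-trimethoxyphenyl)oxolan-2-one | COc1cc(cc(OC)c1OC)[C@H]1OC(=O)C[C@@H]1C
F3 | step 3 | (3S,4S,5S)-4-methyl-3-[(3,4,5-trimethoxyphenyl)methyl]-5-(3,4,5-trimethoxyphenyl)oxolan-2-one | COc1cc(cc(OC)c1OC)[C@H]1OC(=O)[C@@H](Cc2cc(OC)c(OC)c(OC)c2)[C@@H]1C
F4 | step 3 | (3S,4S,5S)-4-methyl-3-[(3,4,5-trimethoxyphenyl)methyl]-5-(3,4,5-trimethoxyphenyl)oxolan-2-ol (anomer mixture) | COc1cc(cc(OC)c1OC)[C@H]1OC(O)[C@@H](Cc2cc(OC)c(OC)c(OC)c2)[C@@H]1C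
F5 | step 4 | [(3S,4S,5S)-4-methyl-5-(3,4,5-trimethoxyphenyl)oxolan-3-yl](3,4,5-trimethoxyphenyl)methanol (carbinol epimers) | COc1cc(cc(OC)c1OC)[C@H]1OC[C@@H](C(O)c2cc(OC)c(OC)c(OC)c2)[C@@H]1C
F6 | step 5 | (2S,3S,4S)-2-(2-bromo-3,4,5-trimethoxyphenyl)-4-[(2-bromo-3,4,5-trimethoxyphenyl)methyl]-3-methyloxolane | COc1cc(c(Br)c(OC)c1OC)[C@H]1OC[C@@H](Cc2cc(OC)c(OC)c(OC)c2Br)[C@@H]1C
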